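Numbering: ring A of the target is O1–C2(=O)–C3–C4–C5. C6 is the benzylic CH2 on C3 and C7 is the carbinol carbon on C4.
Retrosynthetic cuts, in order: both phenols masked as benzyl ethers; O1–C2, which trades ring A for the isomeric γ-lactone ring B (C2–O–C7–C4–C3); C6–aryl; C3–O (spiro-epoxide of a C3=C6 methylidene); last, C4–C7 together with the acyl bond from the C7 oxygen to C2.
Enabling feature: C7 is an aryl carbinol on the methine C4, and the neighbouring C3 carries both the carboxyl carbon C2 and the one-carbon branch C6. C6=C3(C2)–C4 is therefore the transposed skeleton of a 2-carboxyallyl boronate, C7 is an aldehyde carbon, and the C7 oxygen lies 1,4 to C2 and can close ring B.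
Forward: three steps build the boronate chain (C2–C6). The allylboration joins it to the first aryl unit and closes ring B, epoxidation and arylation complete C3 and C6, desilylation opens ring B and closes ring A, and hydrogenolysis frees the phenols.
Stereochemistry: C7 comes from the aldehyde face chosen by a chiral phosphoric acid, C4 from the alkene geometry relayed through a chair, and C3 from oxidation of ring B on the face opposite its two cis substituents.

Key step: step 4

Remark: 4-(benzyloxy)-3-methoxybenzaldehyde is taken as a catalogue compound, and the (R)-configured phosphoric acid is assumed to open the same aldehyde face (Re) as in the crotylboration of aryl aldehydes.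

Step 1
Reactants: 1 methyl acrylate; 2 (tert-butyldimethylsilyloxy)acetaldehyde
Product: 3 methyl 4-[(tert-butyldimethylsilyl)oxy]-3-hydroxy-2-methylidenebutanoate (racemic)
Conditions: 1 (3 equiv), 1,4-diazabicyclo[2.2.2]octane (30 mol %), MeOH, rt
Reagents that add atoms: none
Why: Morita–Baylis–Hillman reaction, in which the amine adds to the acrylate, the zwitterionic enolate attacks the reactive α-silyloxy aldehyde and loss of the amine restores the acrylate; the new carbinol centre is racemic and is erased in step 3.

Step 2
Reactants: 3 methyl 4-[(tert-butyldimethylsilyl)oxy]-3-hydroxy-2-methylidenebutanoate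
Product: 4 methyl 3-acetoxy-4-[(tert-butyldimethylsilyl)oxy]-2-methylidenebutanoate (racemic)
Conditions: Ac2O, pyridine, 4-(dimethylamino)pyridine (5 mol %), CH2Cl2, 0 °C → rt
Reagents that add atoms: acetic anhydride, CC(=O)OC(C)=O
Why: Nucleophile-catalysed O-acylation of a secondary allylic alcohol turns the hydroxyl into a leaving group without touching the silyl ether or the acrylate.

Step 3
Reactants: 4 methyl 3-acetoxy-4-[(tert-butyldimethylsilyl)oxy]-2-methylidenebutanoate
Product: 5 methyl (E)-4-[(tert-butyldimethylsilyl)oxy]-2-[(4,4,5,5-tetramethyl-1,3,2-dioxaborolan-2-yl)methyl]but-2-enoate (CH2OTBS cis to CH2B)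
Conditions: B2pin2 (1.1 equiv), CuCl (1.1 equiv), KOAc (1.1 equiv), LiCl, DMF, rt
Reagents that add atoms: bis(pinacolato)diboron, CC1(C)OB(OC1(C)C)B1OC(C)(C)C(C)(C)O1
Why: Borylcopper SN2' substitution (conjugate borylation of the acrylate CH2, then loss of acetate from the copper enolate) is a known route from Baylis–Hillman acetates to 2-alkoxycarbonyl allylboronates; elimination through the conformer of least allylic strain should place CH2OTBS trans to CO2Me, and a minor geometric isomer can be removed on silica because the ester-deactivated boronate tolerates chromatography.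

Step 4
Reactants: 5 methyl (E)-4-[(tert-butyldimethylsilyl)oxy]-2-[(4,4,5,5-tetramethyl-1,3,2-dioxaborolan-2-yl)methyl]but-2-enoate; 6 4-(benzyloxy)-3-methoxybenzaldehyde
Product: 8 (4R,5R)-5-[4-(benzyloxy)-3-methoxyphenyl]-4-{[(tert-butyldimethylsilyl)oxy]methyl}-3-methylideneoxolan-2-one (cis lactone; ring B), via syn pinacol borate 7 (not isolated)
Conditions: 5 (1.2 equiv), (R)-3,3'-bis(2,4,6-triisopropylphenyl)-1,1'-binaphthyl-2,2'-diyl hydrogen phosphate (10 mol %), 4 Å MS, toluene, rt → 40 °C
Reagents that add atoms: none
Why: Proposed new method: the hydrogen phosphate should bind with its P–OH to the pseudo-axial pinacol oxygen of 5 and with its P=O to the formyl hydrogen of 6, which raises the Lewis acidity of boron so that the ester-deactivated allyl unit adds through a closed six-membered chair, C4 attacking C7 while the double bond moves to C3=C6, at a temperature where the uncatalysed addition is negligible. The closest known reaction types are the thermal or acid-promoted additions of 2-alkoxycarbonyl allylboronates to aldehydes, which end in α-methylene γ-lactones, and the chiral phosphoric acid catalysed allyl- and crotylboration of aryl aldehydes by pinacol boronates; their combination is the untested part. C4 is controlled by the alkene geometry: CH2OTBS, cis to CH2B, is forced axial while the aryl group of the aldehyde sits equatorial, which gives the syn borate 7. C7 is controlled by the catalyst, whose 2,4,6-triisopropylphenyl groups leave the Re face of the bound aldehyde open and so lead to the R carbinol centre. The borate oxygen of 7 then attacks the methyl ester in a 5-exo-trig acyl substitution with loss of MeOBpin and closes ring B, in which the syn relationship appears as cis. The step needs syn selectivity, one aldehyde face and no ionisation of the electron-rich benzylic C7–O bond, which the geometrically pure boronate, the confined catalyst pocket and the weak acid in a non-polar solvent should secure.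

Step 5
Reactants: 8 (4R,5R)-5-[4-(benzyloxy)-3-methoxyphenyl]-4-{[(tert-butyldimethylsilyl)oxy]methyl}-3-methylideneoxolan-2-one
Product: 9 (3R,6R,7R)-6-[4-(benzyloxy)-3-methoxyphenyl]-7-{[(tert-butyldimethylsilyl)oxy]methyl}-1,5-dioxaspiro[2.4]heptan-4-one (epoxide oxygen anti to both ring substituents)
Conditions: t-BuOOH (in decane, 1.5 equiv), n-BuLi (1.2 equiv), THF, −78 → −20 °C
Reagents that add atoms: tert-butyl hydroperoxide, CC(C)(C)OO
Why: Weitz–Scheffer nucleophilic epoxidation of an α-methylene lactone, in which t-BuOOLi adds to C6 and the lactone enolate closes onto the proximal peroxide oxygen from the ring face opposite the cis CH2OTBS and aryl groups; this sets C3 in the sense of the target, and the electron-rich arenes are inert to a nucleophilic oxidant.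

Step 6
Reactants: 10 4-bromo-2-methoxyphenol
Product: 11 1-(benzyloxy)-4-bromo-2-methoxybenzene
Conditions: BnBr, K2CO3, DMF, rt
Reagents that add atoms: benzyl bromide, BrCc1ccccc1
Why: Williamson ether synthesis on a phenoxide with a primary benzylic halide.

Step 7
Reactants: 9 (3R,6R,7R)-6-[4-(benzyloxy)-3-methoxyphenyl]-7-{[(tert-butyldimethylsilyl)oxy]methyl}-1,5-dioxaspiro[2.4]heptan-4-one; 11 1-(benzyloxy)-4-bromo-2-methoxybenzene
Product: 13 (3S,4R,5R)-3-[4-(benzyloxy)-3-methoxybenzyl]-5-[4-(benzyloxy)-3-methoxyphenyl]-4-{[(tert-butyldimethylsilyl)oxy]methyl}-3-hydroxyoxolan-2-one, via arylmagnesium bromide 12 (not isolated)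
Conditions: 11 (1.5 equiv), Mg, THF, 40 °C; then CuI (10 mol %), 9, THF, −40 → −20 °C
Reagents that add atoms: none
Why: Copper-catalysed Grignard opening of a 2,2-disubstituted glycidic ester, in which the arylcopper species attacks the unsubstituted epoxide carbon C6 in SN2 fashion faster at low temperature than the Grignard reagent adds to the lactone carbonyl, so that C6–aryl forms and the C3–O bond keeps its configuration.

Step 8
Reactants: 13 (3S,4R,5R)-3-[4-(benzyloxy)-3-methoxybenzyl]-5-[4-(benzyloxy)-3-methoxyphenyl]-4-{[(tert-butyldimethylsilyl)oxy]methyl}-3-hydroxyoxolan-2-one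
Product: 15 (3S,4R)-3-[4-(benzyloxy)-3-methoxybenzyl]-4-{(R)-[4-(benzyloxy)-3-methoxyphenyl](hydroxy)methyl}-3-hydroxyoxolan-2-one (ring A), via hydroxymethyl lactone 14 (not isolated)
Conditions: Bu4NF (1.1 equiv), THF, 0 °C → rt
Reagents that add atoms: none
Why: Fluoride desilylation followed by base-induced translactonisation (5-exo-trig acyl transfer), in which the C5 alkoxide attacks C2 and releases the C7 alkoxide; the equilibrium should favour ring A because ring B carries three contiguous cis substituents whereas ring A is the lactone of a primary alcohol with its two large groups trans, and no stereocentre is touched.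

Step 9
Reactants: 15 (3S,4R)-3-[4-(benzyloxy)-3-methoxybenzyl]-4-{(R)-[4-(benzyloxy)-3-methoxyphenyl](hydroxy)methyl}-3-hydroxyoxolan-2-one
Product: 16 (3S,4R)-3-hydroxy-4-[(R)-hydroxy(4-hydroxy-3-methoxyphenyl)methyl]-3-(4-hydroxy-3-methoxybenzyl)oxolan-2-one (CNP0352022.1)
Conditions: H2 (1 atm), 10% Pd/C, EtOAc, rt
Reagents that add atoms: none
Why: Catalytic hydrogenolysis of two aryl benzyl ethers under neutral conditions should be much faster than C–O cleavage of the secondary benzylic alcohol at C7, provided acid is excluded and the reaction is stopped after uptake of two equivalents of hydrogen.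

Compound list
1 | methyl acrylate | C=CC(=O)OC | starting material
2 | (tert-butyldimethylsilyloxy)acetaldehyde | O=CCO[Si](C)(C)C(C)(C)C | starting material
3 | methyl 4-[(tert-butyldimethylsilyl)oxy]-3-hydroxy-2-methylidenebutanoate (racemic) | C=C(C(=O)OC)C(O)CO[Si](C)(C)C(C)(C)C | intermediate
4 | methyl 3-acetoxy-4-[(tert-butyldimethylsilyl)oxy]-2-methylidenebutanoate (racemic) | C=C(C(=O)OC)C(OC(C)=O)CO[Si](C)(C)C(C)(C)C | intermediate
5 | methyl (E)-4-[(tert-butyldimethylsilyl)oxy]-2-[(4,4,5,5-tetramethyl-1,3,2-dioxaborolan-2-yl)methyl]but-2-enoate | COC(=O)/C(CB1OC(C)(C)C(C)(C)O1)=C/CO[Si](C)(C)C(C)(C)C | intermediate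
6 | 4-(benzyloxy)-3-methoxybenzaldehyde | COc1cc(C=O)ccc1OCc1ccccc1 | starting material
7 | methyl (3R)-3-{(R)-[4-(benzyloxy)-3-methoxyphenyl][(4,4,5,5-tetramethyl-1,3,2-dioxaborolan-2-yl)oxy]methyl}-4-[(tert-butyldimethylsilyl)oxy]-2-methylidenebutanoate (syn borate, not isolated) | C=C(C(=O)OC)[C@H](CO[Si](C)(C)C(C)(C)C)[C@@H](OB1OC(C)(C)C(C)(C)O1)c1ccc(OCc2ccccc2)c(OC)c1 | intermediate
8 | (4R,5R)-5-[4-(benzyloxy)-3-methoxyphenyl]-4-{[(tert-butyldimethylsilyl)oxy]methyl}-3-methylideneoxolan-2-one | C=C1C(=O)O[C@@H](c2ccc(OCc3ccccc3)c(OC)c2)[C@H]1CO[Si](C)(C)C(C)(C)C | intermediate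
9 | (3R,6R,7R)-6-[4-(benzyloxy)-3-methoxyphenyl]-7-{[(tert-butyldimethylsilyl)oxy]methyl}-1,5-dioxaspiro[2.4]heptan-4-one | O=C1O[C@@H](c2ccc(OCc3ccccc3)c(OC)c2)[C@@H](CO[Si](C)(C)C(C)(C)C)[C@@]12CO2 | intermediate
10 | 4-bromo-2-methoxyphenol | COc1cc(Br)ccc1O | starting material
11 | 1-(benzyloxy)-4-bromo-2-methoxybenzene | COc1cc(Br)ccc1OCc1ccccc1 | intermediate
12 | [4-(benzyloxy)-3-methoxyphenyl]magnesium bromide (not isolated) | COc1cc([Mg]Br)ccc1OCc1ccccc1 | intermediate
13 | (3S,4R,5R)-3-[4-(benzyloxy)-3-methoxybenzyl]-5-[4-(benzyloxy)-3-methoxyphenyl]-4-{[(tert-butyldimethylsilyl)oxy]methyl}-3-hydroxyoxolan-2-one | O=C1O[C@@H](c2ccc(OCc3ccccc3)c(OC)c2)[C@@H](CO[Si](C)(C)C(C)(C)C)[C@@]1(O)Cc1ccc(OCc2ccccc2)c(OC)c1 | intermediate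
14 | (3S,4R,5R)-3-[4-(benzyloxy)-3-methoxybenzyl]-5-[4-(benzyloxy)-3-methoxyphenyl]-3-hydroxy-4-(hydroxymethyl)oxolan-2-one (not isolated) | O=C1O[C@@H](c2ccc(OCc3ccccc3)c(OC)c2)[C@@H](CO)[C@@]1(O)Cc1ccc(OCc2ccccc2)c(OC)c1 | intermediate
15 | (3S,4R)-3-[4-(benzyloxy)-3-methoxybenzyl]-4-{(R)-[4-(benzyloxy)-3-methoxyphenyl](hydroxy)methyl}-3-hydroxyoxolan-2-one | COc1cc(C[C@@]2(O)C(=O)OC[C@@H]2[C@@H](O)c2ccc(OCc3ccccc3)c(OC)c2)ccc1OCc1ccccc1 | intermediate
16 | (3S,4R)-3-hydroxy-4-[(R)-hydroxy(4-hydroxy-3-methoxyphenyl)methyl]-3-(4-hydroxy-3-methoxybenzyl)oxolan-2-one | COc1cc(C[C@@]2(O)C(=O)OC[C@@H]2[C@@H](O)c2ccc(O)c(OC)c2)ccc1O | target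

Total step count: 9. Longest linear sequence: 8 steps (1, 2, 3, 4, 5, 7, 8, 9). Step 6 lies on a side branch.

Steps most likely to fail

(a) Risk at step 4 (the labelled step). The ester may lower the nucleophilicity of the allyl unit so far that hydrogen-bond activation does not bring the addition into a useful temperature range. Heating would then let the uncatalysed racemic pathway take part. Long contact with acid could also ionise the benzylic C7–O bond and convert cis lactone into trans lactone.

The fallback uses known chemistry throughout, sets out from 5 and comes back at 8. The deactivating carboxyl group is lowered to the alcohol level before C4–C7 is made and is raised again afterwards.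
- i-Bu2AlH (CH2Cl2, −78 °C) reduces 5 to (E)-4-[(tert-butyldimethylsilyl)oxy]-2-[(4,4,5,5-tetramethyl-1,3,2-dioxaborolan-2-yl)methyl]but-2-en-1-ol F1.
- Et3SiCl and imidazole convert it into its triethylsilyl ether F2.
- This is an ordinary alkyl-substituted pinacol allylboronate with the γ-substituent cis to CH2B, the class for which phosphoric acid catalysed crotylboration of aryl aldehydes is established. With 6 and the same hydrogen phosphate (5 mol %, toluene, −30 °C) it should give, after work-up, the syn homoallylic alcohol F3 with the C4 and C7 configuration of the main route.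
- Pyridinium p-toluenesulfonate in MeOH at 0 °C removes only the triethylsilyl group and gives the 1,4-diol F4.
- 2,2,6,6-Tetramethylpiperidin-1-oxyl (10 mol %) with PhI(OAc)2 in CH2Cl2 oxidises the primary allylic alcohol. The hydroxy enal closes to the lactol, which is oxidised on to 8.

(b) Risk at step 7. Three processes compete with attack at C6: addition of the arylmagnesium species to the activated lactone carbonyl, opening of the epoxide by bromide from the magnesium salts, and reductive cleavage of C3–O by electron transfer from copper.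

The fallback sets out from 8 and comes back at 13, so it also bypasses step 5. The order of C–C and C–O bond formation is reversed.
- Copper-catalysed conjugate addition of 12 (CuI 10 mol %, THF, −78 → −40 °C) to the methylidene lactone 8 gives the α-benzyl lactone F5. It forms as a mixture of C3 epimers, which is of no consequence.
- KN(SiMe3)2 (THF, −78 °C) then forms the enolate. 2-(Phenylsulfonyl)-3-phenyloxaziridine hydroxylates it from the face opposite the two cis substituents of ring B and gives 13.

(c) Risk at step 8. The acyl transfer may stall, because the direct path runs through a strained bicyclic tetrahedral intermediate. It may also stop at an equilibrium between the ring B and ring A lactones.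

The fallback sets out from 13 and comes back at 15. Equilibration is replaced by full opening and kinetically controlled re-closure.
- HF·pyridine (THF, 0 °C) gives 14, now isolated.
- LiOH (THF–H2O, 0 °C) opens ring B, and careful acidification to pH 5 gives the trihydroxy acid F6.
- N-(3-dimethylaminopropyl)-N'-ethylcarbodiimide hydrochloride (CH2Cl2, 0 °C) activates the carboxyl group. The unhindered primary C5–OH should capture it faster than the secondary benzylic C7–OH, which gives 15.

Further compounds
F1 | step 4 | (E)-4-[(tert-butyldimethylsilyl)oxy]-2-[(4,4,5,5-tetramethyl-1,3,2-dioxaborolan-2-yl)methyl]but-2-en-1-ol | OC/C(CB1OC(C)(C)C(C)(C)O1)=C/CO[Si](C)(C)C(C)(C)C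
F2 | step 4 | (E)-4-[(tert-butyldimethylsilyl)oxy]-2-[(4,4,5,5-tetramethyl-1,3,2-dioxaborolan-2-yl)methyl]-1-[(triethylsilyl)oxy]but-2-ene | CC[Si](CC)(CC)OC/C(CB1OC(C)(C)C(C)(C)O1)=C/CO[Si](C)(C)C(C)(C)C
F3 | step 4 | (1R,2R)-1-[4-(benzyloxy)-3-methoxyphenyl]-2-{[(tert-butyldimethylsilyl)oxy]methyl}-3-{[(triethylsilyl)oxy]methyl}but-3-en-1-ol | C=C(CO[Si](CC)(CC)CC)[C@H](CO[Si](C)(C)C(C)(C)C)[C@@H](O)c1ccc(OCc2ccccc2)c(OC)c1
F4 | step 4 | (1R,2R)-1-[4-(benzyloxy)-3-methoxyphenyl]-2-{[(tert-butyldimethylsilyl)oxy]methyl}-3-methylidenebutane-1,4-diol | C=C(CO)[C@H](CO[Si](C)(C)C(C)(C)C)[C@@H](O)c1ccc(OCc2ccccc2)c(OC)c1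
F5 | step 7 | (4R,5R)-3-[4-(benzyloxy)-3-methoxybenzyl]-5-[4-(benzyloxy)-3-methoxyphenyl]-4-{[(tert-butyldimethylsilyl)oxy]methyl}oxolan-2-one (C3 epimers) | O=C1O[C@@H](c2ccc(OCc3ccccc3)c(OC)c2)[C@@H](CO[Si](C)(C)C(C)(C)C)C1Cc1ccc(OCc2ccccc2)c(OC)c1
F6 | step 8 | (2S,3R,4R)-2-[4-(benzyloxy)-3-methoxybenzyl]-4-[4-(benzyloxy)-3-methoxyphenyl]-2,4-dihydroxy-3-(hydroxymethyl)butanoic acid | O=C(O)[C@](O)(Cc1ccc(OCc2ccccc2)c(OC)c1)[C@H](CO)[C@@H](O)c1ccc(OCc2ccccc2)c(OC)c1
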